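The amounts set the problem: 0.50 mM of substrate is charged, while the gas it needs saturates at 0.13 mM, less than that charge, so the gas must arrive over time.

substrate 0.50 mM; gas phase 0.13 mM (held); protic impurity 0.0250 mM; time 40 s

    gas phase ⇌ dissolved gas, rate k1*(csat - [dissolved gas]) (k1 = 0.28 /s, csat = 0.13 mM)
    substrate + dissolved gas → target (k2 = 4500 /M/s)
    substrate → side product A (k3 = 0.016 /s)
    2 substrate → homo dimer (k4 = 0.049 /M/s)
    dissolved gas + protic impurity → quenched reagent (k5 = 730 /M/s)
    substrate + target → side product B (k6 = 1400 /M/s)

- in percentages every species weighs as the substrate in it: one homo dimer or side product B counts as two
- a step written with two of one species runs at k times the square of its concentration and takes two of it each time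
- at the start none of the gas is dissolved
- run time (flask): 40 s

* how much target there is at 40 s, in percent of the substrate charged
* the change that raises the amount of target at 40 s, in percent of the substrate charged most ("none" if none brings more than 2 percentage points) (teal / red / none)
* amount of target at 40 s, in percent of the substrate charged, after teal

First I ask which numbers must be known well. The homo dimer constant may be far off: that step's half-life of 20400 s is much longer than the 40 s run. The quenching constant matters little too, since dissolved gas has a half-life of 38 s against the impurity but 0.31 s against substrate. That 0.31 s is also shorter than the transfer half-life of 2.48 s, so for a rough estimate I treat transfer as the rate-limiting step and count gas as consumed on arrival. This is a simplification: the 0.31 s holds for substrate as charged, so I keep the coupling constant among the numbers to know well. Side product A matters somewhat: it starts at 0.00800 mM/s, and I drop it, so my figure should run high. The transfer coefficient and the saturation concentration must be known well too, since they give the gas supply, and so must the constant for side product B, because target's half-life of 0.99 s is short against 40 s.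

Now the number. With gas counted as consumed on arrival, target forms at S = 0.0364 mM/s, the transfer rate into a solution kept empty, and substrate A destroys target P at k·A·P, where k is the constant for side product B. So P tracks S/(kA), climbing as A falls, until the two meet. That gives the meeting level P* = √(S/k) = 0.161 mM. Errors in its inputs enter as square roots. Joining this level to the charge c by a guessed shape, Y = P*/(P* + c), I get 24.4%. Doubling S gives 31.3% for teal. Red doubles S too, but supplies more than teal once dissolved gas is present, so I choose red.

The forecast says 24.8%, red and 29%, noting that “faster gas supply shortens that overlap”.

The simulation gives 22.4% of target in the flask, with side product B at 68.6%. Teal gives 29.1%, a gain of 6.7 percentage points, and red gains 10 points, so the choice is red. The neighbouring flask charges 0.20 mM of substrate with the same P*, so Y gives 44.6% there. That neighbouring flask gives 47.4% of target, with side product B at 45.5%.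

The numbers of this flask were drawn at random within sensible limits.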